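**Retrosynthetic overview**
1. The target comes from desilylation and angeloylation of a 7,9-bis-TIPS benzoxepane allylic alcohol. The arene is bought, and the oxepane is the only ring made, late in the route.
2. The oxepane and the exocyclic allylic alcohol both come from one base-triggered cascade of an acyclic ortho-acetoxyaryl (7R,8R,10R)-bis-epoxide. The sequence is phenoxide, ortho-quinone methide (benzylic epoxide opens, C8–O kept), 2-alkenylphenoxide, then 7-exo-tet opening of the terminal epoxide (C10 inverted). This is the bisabolene-epoxide path thought to lead to heliannuol-type ethers.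
3. Both stereocentres come from one double Shi epoxidation of an (E)-aryl skipped diene (an aromatic bisabolene).
4. The diene comes from Negishi coupling of an aryl bromide with the alkenyl metal made by hydrozirconation of 6-methylhept-5-en-2-yne (propynyl Grignard plus prenyl bromide).
5. The aryl bromide comes from 2,4-dihydroxy-3-methylbenzaldehyde by silylation, Baeyer–Villiger oxidation and ortho-bromination/acetylation.

Numbering: side chain C7 (benzylic)–C8–C9–C10–C11 becomes C5, C4, C3, C2 and the carbinol carbon of the 1-benzoxepine. The target SMILES decodes as (2S,4R), 2,4-trans, with a (Z)-ester.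

Assumption: the D-fructose-derived ketone shows its usual facial sense, giving (R,R) from E-trisubstituted olefins and (R) from a prenyl olefin.

**Step 1**
Reactants: 1 2,4-dihydroxy-3-methylbenzaldehyde
Product: 2 3-methyl-2,4-bis(triisopropylsilyloxy)benzaldehyde
Conditions: TIPSOTf (2.4 equiv), 2,6-lutidine, CH2Cl2, 0 °C → rt
Reagents that add atoms: triisopropylsilyl trifluoromethanesulfonate (TIPSOTf), CC(C)[Si](C(C)C)(C(C)C)OS(=O)(=O)C(F)(F)F
Why: Phenol O-silylation with the silyl triflate caps both OH groups, including the hydrogen-bonded and flanked 2-OH, as base-robust and fluoride-labile ethers.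

**Step 2**
Reactants: 2 3-methyl-2,4-bis(triisopropylsilyloxy)benzaldehyde
Product: 4 3-methyl-2,4-bis(triisopropylsilyloxy)phenol, via aryl formate 3 (not isolated)
Conditions: mCPBA, CH2Cl2, 0 °C → rt; then Et3N (cat.), MeOH, rt
Reagents that add atoms: 3-chloroperbenzoic acid (mCPBA), OOC(=O)c1cccc(Cl)c1
Why: In this Baeyer–Villiger (Dakin-type) oxidation the electron-rich aryl group migrates and the labile formate is methanolysed, so the formyl carbon becomes the one phenol that differs from the two silylated ones.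

**Step 3**
Reactants: 4 3-methyl-2,4-bis(triisopropylsilyloxy)phenol
Product: 6 6-bromo-3-methyl-2,4-bis(triisopropylsilyloxy)phenyl acetate, via bromophenol 5 (not isolated)
Conditions: NBS (1.0 equiv), i-Pr2NH (10 mol %), CH2Cl2, −20 °C, dark; then Ac2O, Et3N, DMAP (cat.), 0 °C → rt
Reagents that add atoms: N-bromosuccinimide, O=C1CCC(=O)N1Br; acetic anhydride, CC(=O)OC(C)=O
Why: Amine-catalysed ortho-bromination (electrophilic aromatic substitution through a phenol-bound N-bromoamine) hits the only free position ortho to the OH, the other CH being shielded by a TIPS group, and immediate acetylation masks the oxidation-prone phenol.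

**Step 4**
Reactants: 7 1-propynylmagnesium bromide; 8 prenyl bromide (1-bromo-3-methylbut-2-ene)
Product: 9 6-methylhept-5-en-2-yne
Conditions: CuI (5 mol %), THF, 0 °C → rt
Reagents that add atoms: none
Why: Copper-catalysed alkynyl Grignard–allyl halide coupling runs SN2 at the primary carbon of prenyl bromide and gives the skipped enyne.

**Step 5**
Reactants: 9 6-methylhept-5-en-2-yne; 6 6-bromo-3-methyl-2,4-bis(triisopropylsilyloxy)phenyl acetate
Product: 12 3-methyl-6-[(2E)-6-methylhepta-2,5-dien-2-yl]-2,4-bis(triisopropylsilyloxy)phenyl acetate, via alkenylzirconocene chloride 10 (not isolated), via alkenylzinc chloride 11 (not isolated)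
Conditions: 9 (1.5 equiv), Cp2Zr(H)Cl (slight excess over 9), THF, rt; ZnCl2, 0 °C; then 6, Pd(OAc)2 (3 mol %), 2-dicyclohexylphosphino-2',6'-dimethoxybiphenyl (SPhos, 6 mol %), THF, 45 °C
Reagents that add atoms: none
Why: syn-Hydrozirconation places Zr on the methyl-bearing alkyne carbon (about 9:1 after equilibration, trisubstituted alkene untouched), and transmetalation followed by Negishi coupling with retention fixes the E geometry (aryl trans to C9).

**Step 6**
Reactants: 12 3-methyl-6-[(2E)-6-methylhepta-2,5-dien-2-yl]-2,4-bis(triisopropylsilyloxy)phenyl acetate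
Product: 13 6-[(2R,3R)-3-{[(2R)-3,3-dimethyloxiran-2-yl]methyl}-2-methyloxiran-2-yl]-3-methyl-2,4-bis(triisopropylsilyloxy)phenyl acetate
Conditions: 1,2:4,5-di-O-isopropylidene-β-D-erythro-2,3-hexodiulo-2,6-pyranose (Shi ketone from D-fructose, 60 mol %), KHSO5 (as 2KHSO5·KHSO4·K2SO4, 3 equiv), K2CO3, Bu4NHSO4, MeCN–CH2(OMe)2–aq Na2B4O7 buffer (pH 10.5), −5 → 0 °C
Reagents that add atoms: potassium peroxymonosulfate, [K+].[O-]S(=O)(=O)OO
Why: A double Shi asymmetric epoxidation (spiro dioxirane transition state) sets 7R,8R on the E-trisubstituted styrene and 10R on the prenyl olefin with one catalyst; the two independent events amplify the ee of the major diastereomer, and the doubly flanked aryl acetate should survive as enol esters do under these conditions.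

**Step 7**
Reactants: 13 6-[(2R,3R)-3-{[(2R)-3,3-dimethyloxiran-2-yl]methyl}-2-methyloxiran-2-yl]-3-methyl-2,4-bis(triisopropylsilyloxy)phenyl acetate
Product: 17 (2S,4R)-2-(2-hydroxypropan-2-yl)-8-methyl-5-methylidene-7,9-bis(triisopropylsilyloxy)-2,3,4,5-tetrahydro-1-benzoxepin-4-ol, via potassium phenoxide 14 (not isolated), via ortho-quinone methide alkoxide 15 (not isolated), via 2-alkenylphenoxide 16 (not isolated)
Conditions: KOt-Bu (1.3 equiv), THF–t-BuOH 5:1, −20 °C → 45 °C; aq NH4Cl
Reagents that add atoms: none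
Why: Proposed new method: tert-butoxide removes the acetyl group; the ortho phenoxide then pushes open the strained tertiary benzylic C7–O bond to the quinone methide (C8–O untouched, 8R kept); t-BuOH/t-BuO− shuttles a proton from the C7 methyl group so that the ring rearomatises to the 2-(1-methylidenealkyl)phenoxide; only then, because the trans epoxide cannot sit in a seven-membered ring, can the phenoxide open the terminal epoxide 7-exo-tet at the less substituted C10 with inversion (10R → 2S); the closest known reaction types are base- or fluoride-triggered ortho-quinone methide generation from ortho-hydroxybenzyl leaving groups, tautomerisation of alkyl-substituted quinone methides to 2-alkenylphenols, and base-mediated 7-exo phenoxide–epoxide closure to heliannuol-type benzoxepanes.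

**Step 8**
Reactants: 17 (2S,4R)-2-(2-hydroxypropan-2-yl)-8-methyl-5-methylidene-7,9-bis(triisopropylsilyloxy)-2,3,4,5-tetrahydro-1-benzoxepin-4-ol; 18 angelic acid ((2Z)-2-methylbut-2-enoic acid)
Product: 19 (2S,4R)-2-(2-hydroxypropan-2-yl)-8-methyl-5-methylidene-7,9-bis(triisopropylsilyloxy)-2,3,4,5-tetrahydro-1-benzoxepin-4-yl (2Z)-2-methylbut-2-enoate
Conditions: 18, 2,4,6-Cl3C6H2COCl, Et3N, PhMe, rt; then 17, 75 °C
Reagents that add atoms: none
Why: Yamaguchi-type mixed-anhydride esterification without a nucleophilic catalyst acylates only the secondary allylic OH (the tertiary carbinol is inert and the phenols are silylated), avoids Z-to-E leakage to the tiglate, and breaks no bond at C4.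

**Step 9**
Reactants: 19 (2S,4R)-2-(2-hydroxypropan-2-yl)-8-methyl-5-methylidene-7,9-bis(triisopropylsilyloxy)-2,3,4,5-tetrahydro-1-benzoxepin-4-yl (2Z)-2-methylbut-2-enoate
Product: 20 (2S,4R)-7,9-dihydroxy-2-(2-hydroxypropan-2-yl)-8-methyl-5-methylidene-2,3,4,5-tetrahydro-1-benzoxepin-4-yl (2Z)-2-methylbut-2-enoate (CNP0160456.1)
Conditions: Bu4NF, AcOH (1:1, 2.5 equiv), THF, 0 °C, under argon
Reagents that add atoms: none
Why: Acetic-acid-buffered fluoride desilylation cleaves aryl silyl ethers within minutes, while the buffer protects the angelate, the allylic ester and the air-sensitive hydroquinone-type product from base.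

**Compound list**
1 | 2,4-dihydroxy-3-methylbenzaldehyde | Cc1c(O)ccc(C=O)c1O | starting material
2 | 3-methyl-2,4-bis(triisopropylsilyloxy)benzaldehyde | Cc1c(O[Si](C(C)C)(C(C)C)C(C)C)ccc(C=O)c1O[Si](C(C)C)(C(C)C)C(C)C | intermediate
3 | 3-methyl-2,4-bis(triisopropylsilyloxy)phenyl formate | Cc1c(O[Si](C(C)C)(C(C)C)C(C)C)ccc(OC=O)c1O[Si](C(C)C)(C(C)C)C(C)C | intermediate
4 | 3-methyl-2,4-bis(triisopropylsilyloxy)phenol | Cc1c(O[Si](C(C)C)(C(C)C)C(C)C)ccc(O)c1O[Si](C(C)C)(C(C)C)C(C)C | intermediate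
5 | 6-bromo-3-methyl-2,4-bis(triisopropylsilyloxy)phenol | Cc1c(O[Si](C(C)C)(C(C)C)C(C)C)cc(Br)c(O)c1O[Si](C(C)C)(C(C)C)C(C)C | intermediate
6 | 6-bromo-3-methyl-2,4-bis(triisopropylsilyloxy)phenyl acetate | Cc1c(O[Si](C(C)C)(C(C)C)C(C)C)cc(Br)c(OC(C)=O)c1O[Si](C(C)C)(C(C)C)C(C)C | intermediate
7 | 1-propynylmagnesium bromide | CC#C[Mg]Br | starting material
8 | prenyl bromide | CC(C)=CCBr | starting material
9 | 6-methylhept-5-en-2-yne | CC#CCC=C(C)C | intermediate
10 | chloro[(2E)-6-methylhepta-2,5-dien-2-yl]zirconocene (Cp rings drawn sigma-bound) | C/C(=C\CC=C(C)C)[Zr](Cl)(C1C=CC=C1)C1C=CC=C1 | intermediate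
11 | [(2E)-6-methylhepta-2,5-dien-2-yl]zinc chloride | C/C(=C\CC=C(C)C)[Zn]Cl | intermediate
12 | 3-methyl-6-[(2E)-6-methylhepta-2,5-dien-2-yl]-2,4-bis(triisopropylsilyloxy)phenyl acetate | Cc1c(O[Si](C(C)C)(C(C)C)C(C)C)cc(/C(C)=C/CC=C(C)C)c(OC(C)=O)c1O[Si](C(C)C)(C(C)C)C(C)C | intermediate
13 | (7R,8R,10R)-bis-epoxide aryl acetate | Cc1c(O[Si](C(C)C)(C(C)C)C(C)C)cc([C@@]2(C)O[C@@H]2C[C@H]2OC2(C)C)c(OC(C)=O)c1O[Si](C(C)C)(C(C)C)C(C)C | intermediate
14 | potassium phenoxide of the (7R,8R,10R)-bis-epoxide | Cc1c(O[Si](C(C)C)(C(C)C)C(C)C)cc([C@@]2(C)O[C@@H]2C[C@H]2OC2(C)C)c([O-])c1O[Si](C(C)C)(C(C)C)C(C)C.[K+] | intermediate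
15 | ortho-quinone methide (8R)-alkoxide, (10R)-epoxide intact, exocyclic C=C geometry open | CC1=C(O[Si](C(C)C)(C(C)C)C(C)C)C(=O)C(=C(C)[C@H]([O-])C[C@H]2OC2(C)C)C=C1O[Si](C(C)C)(C(C)C)C(C)C.[K+] | intermediate
16 | potassium 2-[(3R)-3-hydroxy-4-((2R)-3,3-dimethyloxiran-2-yl)but-1-en-2-yl]phenoxide | Cc1c(O[Si](C(C)C)(C(C)C)C(C)C)cc(C(=C)[C@H](O)C[C@H]2OC2(C)C)c([O-])c1O[Si](C(C)C)(C(C)C)C(C)C.[K+] | intermediate
17 | (2S,4R)-2-(2-hydroxypropan-2-yl)-8-methyl-5-methylidene-7,9-bis(triisopropylsilyloxy)-2,3,4,5-tetrahydro-1-benzoxepin-4-ol | C=C1c2cc(O[Si](C(C)C)(C(C)C)C(C)C)c(C)c(O[Si](C(C)C)(C(C)C)C(C)C)c2O[C@H](C(C)(C)O)C[C@H]1O | intermediate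
18 | angelic acid | C/C=C(/C)C(=O)O | starting material
19 | bis-TIPS ether of the target | C=C1c2cc(O[Si](C(C)C)(C(C)C)C(C)C)c(C)c(O[Si](C(C)C)(C(C)C)C(C)C)c2O[C@H](C(C)(C)O)C[C@H]1OC(=O)/C(C)=C\C | intermediate
20 | CNP0160456.1, (2S,4R) | C=C1c2cc(O)c(C)c(O)c2O[C@H](C(C)(C)O)C[C@H]1OC(=O)/C(C)=C\C | target

**Step count**
Total step count: 9. Longest linear sequence: 8 (steps 1, 2, 3, 5, 6, 7, 8, 9).

**Three steps most likely to fail**

**Step 7 (cascade).** The quinone methide 15 may collapse by a 1,2-hydride shift to the C8 ketone, or be trapped, before it tautomerises.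
- The fallback sets out from 13 and comes back at 17. It swaps tautomerisation for addition followed by elimination.
- 13 is treated with PhSeH (1.2 equiv) and KOt-Bu (2.4 equiv) in THF–t-BuOH at −20 °C. The soft selenolate adds to C7 of 15 faster than any rearrangement and gives the acyclic benzylic phenyl selenide F1.
- Warming to 45 °C closes the ring by the same 7-exo opening to the 5-methyl-5-(phenylselanyl)benzoxepan-4-ol F2.
- H2O2 and pyridine in CH2Cl2 at 0 °C give the benzoxepane selenoxide F3. Its syn elimination runs away from the carbinol carbon into the methyl group and delivers 17.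

**Step 6 (double Shi epoxidation).** The ortho-substituted styrene may react slowly or with low selectivity. The aryl acetate or the benzylic epoxide may also not survive pH 10.5.
- The fallback sets out from 6 and comes back at 17. It gives up the second epoxide and sets C4 by late substrate-controlled allylic hydroxylation.
- 6-Methylhept-5-en-2-one is condensed with 2,4,6-triisopropylbenzenesulfonohydrazide to the sulcatone trisylhydrazone F4.
- n-BuLi (2 equiv, Shapiro reaction) gives 6-methylhepta-1,5-dien-2-yllithium F5, and ZnCl2 gives 6-methylhepta-1,5-dien-2-ylzinc chloride F6.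
- Negishi coupling with 6 under the step 5 catalyst gives the 1,1-disubstituted styrene acetate F7.
- One Shi epoxidation, for which only the prenyl olefin is reactive enough, gives the (10R)-monoepoxide acetate F8.
- KOt-Bu in THF–t-BuOH closes it 7-exo to the (2S)-5-methylidene benzoxepane F9.
- SeO2 (cat.) with t-BuOOH in CH2Cl2 (ene reaction, then [2,3] shift) should replace the pseudo-axial C4–H, trans to the equatorial C2 substituent, and give 17.

**Step 3 (ortho-bromination).** The para-silyloxyphenol may be oxidised to a quinone, or may brominate at the CH ortho/para to the two silyloxy groups.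
- The fallback sets out from 4 and comes back at 12. It uses a directed C–H borylation and reverses the polarity of the coupling.
- 4 with Et2SiH2 and [Ir(cod)Cl]2 (cat.) gives the diethylhydrosilyl aryl ether F10.
- B2pin2, [Ir(cod)Cl]2 and 4,4'-di-tert-butyl-2,2'-bipyridine in THF at 80 °C borylate the only CH within reach of the Si–H group, giving the ortho-boryl hydrosilyl ether F11.
- Quenching 10 with I2 gives (E)-2-iodo-6-methylhepta-2,5-diene F12.
- Suzuki coupling of F11 with F12 (Pd(dppf)Cl2, aq K3PO4, THF, 50 °C) also cleaves the Si–O bond and gives the free (E)-2-alkenylphenol F13.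
- Ac2O, Et3N and DMAP convert F13 into 12.

**Further compounds**
F1 | step 7 | acyclic benzylic phenyl selenide (C7 epimers, 8R,10R) | CC([Se]c1ccccc1)(c1cc(O[Si](C(C)C)(C(C)C)C(C)C)c(C)c(O[Si](C(C)C)(C(C)C)C(C)C)c1O)[C@H](O)C[C@H]1OC1(C)C
F2 | step 7 | 5-methyl-5-(phenylselanyl)benzoxepan-4-ol (2S,4R, C5 epimers) | CC1([Se]c2ccccc2)c2cc(O[Si](C(C)C)(C(C)C)C(C)C)c(C)c(O[Si](C(C)C)(C(C)C)C(C)C)c2O[C@H](C(C)(C)O)C[C@H]1O
F3 | step 7 | benzoxepane selenoxide (2S,4R, C5 and Se epimers) | CC1([Se](=O)c2ccccc2)c2cc(O[Si](C(C)C)(C(C)C)C(C)C)c(C)c(O[Si](C(C)C)(C(C)C)C(C)C)c2O[C@H](C(C)(C)O)C[C@H]1O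
F4 | step 6 | sulcatone trisylhydrazone | CC(CCC=C(C)C)=NNS(=O)(=O)c1c(C(C)C)cc(C(C)C)cc1C(C)C
F5 | step 6 | 6-methylhepta-1,5-dien-2-yllithium | [Li]C(=C)CCC=C(C)C
F6 | step 6 | 6-methylhepta-1,5-dien-2-ylzinc chloride | Cl[Zn]C(=C)CCC=C(C)C
F7 | step 6 | 1,1-disubstituted styrene acetate | Cc1c(O[Si](C(C)C)(C(C)C)C(C)C)cc(C(=C)CCC=C(C)C)c(OC(C)=O)c1O[Si](C(C)C)(C(C)C)C(C)C
F8 | step 6 | (10R)-monoepoxide acetate | Cc1c(O[Si](C(C)C)(C(C)C)C(C)C)cc(C(=C)CC[C@H]2OC2(C)C)c(OC(C)=O)c1O[Si](C(C)C)(C(C)C)C(C)C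
F9 | step 6 | (2S)-5-methylidene benzoxepane | C=C1c2cc(O[Si](C(C)C)(C(C)C)C(C)C)c(C)c(O[Si](C(C)C)(C(C)C)C(C)C)c2O[C@H](C(C)(C)O)CC1
F10 | step 3 | diethylhydrosilyl aryl ether | CC[SiH](CC)Oc1ccc(O[Si](C(C)C)(C(C)C)C(C)C)c(C)c1O[Si](C(C)C)(C(C)C)C(C)C
F11 | step 3 | ortho-boryl hydrosilyl ether | CC[SiH](CC)Oc1c(B2OC(C)(C)C(C)(C)O2)cc(O[Si](C(C)C)(C(C)C)C(C)C)c(C)c1O[Si](C(C)C)(C(C)C)C(C)C
F12 | step 3 | (E)-2-iodo-6-methylhepta-2,5-diene | C/C(I)=C\CC=C(C)C
F13 | step 3 | free (E)-2-alkenylphenol | Cc1c(O[Si](C(C)C)(C(C)C)C(C)C)cc(/C(C)=C/CC=C(C)C)c(O)c1O[Si](C(C)C)(C(C)C)C(C)C
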